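(All constants were drawn at random within sensible limits; the flask was simulated.)

A process chemist who wants the intermediate in hand at the end of a run has to hold it between two rates: the making, from substrate and reagent, and the draining, to the target and the isomer of the product.

| flask | substrate | reagent | time | remark |
|---|---|---|---|---|
| south | 43 mM | 0.700 equiv | 30 h | a closed flask charged with all of it at once and left for 30 h |
| north-east | 43 mM | 0.700 equiv |  | a single well-mixed tank run continuously and read at steady state, 30 h in it on average |
| north-west | 43 mM | 0.700 equiv |  | a single well-mixed tank run continuously and read at steady state, 90.0 h in it on average |
| south-east | 43 mM | 0.700 equiv (fed, over 30.0 h) | 30 h | all but reagent at the start; reagent goes in evenly over 30.0 h, the run ends at 30 h |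

    reagent + target → over-reaction product (k1 = 1.0 M⁻¹ h⁻¹)
    substrate + reagent → intermediate + by-product (k2 = 5.4 M⁻¹ h⁻¹)
    intermediate ⇌ target (K3 = 0.83, k3 = 0.050 h⁻¹)
    intermediate ⇌ isomer of the product (K4 = 2.9, k4 = 0.026 h⁻¹)

1. the set-up with the highest amount of intermediate at the outlet or at the end, in percent of the substrate put in ("none" if the first two lie within 2 percentage points) (south / north-east / north-west / south-east / none)
2. amount of intermediate at the outlet or at the end, in percent of the substrate put in, south
3. amount of intermediate at the outlet or at the end, in percent of the substrate put in, north-east
4. amount of intermediate at the outlet or at the end, in percent of the substrate put in, north-west
5. amount of intermediate at the outlet or at the end, in percent of the substrate put in, south-east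

We follow south-east in slow motion, since there the reagent enters evenly and the making can be reckoned from the feed. The intermediate leaves by two forward steps whose constants add to a drain constant of 0.0760 h⁻¹, a mean stay of 13.2 h. In the first instants the substrate stands at its full 43 mM, so a drop of reagent meets a pseudo-first-order surrounding and lasts 4.31 h, which is shorter than that stay, and we therefore take the feed of 1.00 mM h⁻¹ as the rate of making.

In the middle the intermediate climbs towards its standing level, the feed as a share of the substrate charged per hour divided by the drain constant, which is 30.7%. It climbs on the clock of the drain constant, and by the end of the feed it has covered 89.8% of the way, which gives 27.6%.

What is about to matter is a crossing: the reagent's life equals the mean stay when the substrate has fallen to 14.1 mM, and past that point the making would lag behind the feed. The full charge of reagent could take the substrate down to 12.9 mM, below the crossing, so the crossing can come near the end of the feed at the earliest. Two things we left out pull opposite ways: reagent still waiting in the flask lowers our figure, and the return from the target, at 0.0602 h⁻¹, a constant larger than the forward one, raises it. Our reckoning goes no further than this flask.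

The forecast gave 26.5% for south, 23.6% for north-east, 18.9% for north-west and 29% for south-east, above our figure, and chose south-east, holding that “Feeding the reagent over the run makes the intermediate late”. The simulation gives 25.1% for south, 23.5% for north-east, 18.9% for north-west and 28.1% for south-east, and so south-east.

In south-east the intermediate has a half-life of 9.12 h by the two forward steps together, while at 16.4 h the reagent has a half-life of 4.1 h by its reaction with substrate, which is shorter, and at 30.0 h the substrate stands at 47.4% of its charge, or 20.4 mM, still above the crossing. For the neighbour of south-east charged with 0.170 equiv of reagent, the other charges and the time held, the standing level scales with the charge to 7.46%, the same climb brings that to 6.69% at the end of the feed, and that flask ends with 7.75% of intermediate.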